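**Plan**

- Cuts, in retrosynthetic order: C16=C17 back to a C16 ketone (a temporary α-keto ester); then C13–C14 and C6–C8 together; then the lactone C7–O bond and C9–C10; ring A goes back to 4,4-dimethylcyclohex-2-enone.
- Enabling feature: C8, the quaternary α-carbon of the C7/C20 δ-lactone, carries both the C14 methylene (β to C7=O, bonded to C13) and the C6 carbinol. An α-methylene lactone can therefore accept C13 at C14 and pass its enolate on to a C6 aldehyde. A ketone at C16 makes C13–H acidic and is methylenated afterwards.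
- Forward: the ring A piece (C1–C6, C10, C20) and the chain (C7–C9, C11–C16) are joined by O-allylation/Claisen rearrangement (C9–C10). The lactone ring is closed next. One base-triggered domino then closes ring C (C13–C14) and the cyclopentane C5–C6–C8–C9–C10 (C6–C8). Methylenation and desilylation finish.
- Stereochemistry: C5 from the Rh/(R)-BINAP 1,4-addition; C11 from (S)-butane-1,2,4-triol acetonide (chiral pool); C10 and C9 from the chair Claisen anti to the C5 side chain; C1 from axial hydride delivery; C8, C6 and C13 in the key step.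

Key step: step 15

Remark: ent-kaurane numbering is used for the carbons of all intermediates (C7 lactone carbonyl, C15 ester carbon, C17 exocyclic methylene, C20 lactone CH2). The facial sense of the Rh/(R)-BINAP addition is assumed to follow that known for 2-cyclohexenone; if it does not, (S)-BINAP is used.

**Route**

Step 1
Reactants: 1 4,4-dimethylcyclohex-2-en-1-one; 2 hex-1-yne
Product: 5 (3R)-3-[(E)-hex-1-enyl]-2-(hydroxymethylidene)-4,4-dimethylcyclohexan-1-one, via alkenylborane 3 (not isolated), via boron enolate 4 (not isolated)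
Conditions: 9-BBN, THF, 0 °C to rt (on 2); then 1, [Rh(OMe)(cod)]2 (cat.), (R)-BINAP, toluene, 80 °C; then n-BuLi, −78 °C; CF3CH2OCHO; aq. HCl
Reagents that add atoms: 2,2,2-trifluoroethyl formate, O=COCC(F)(F)F
Why: Rhodium-catalysed asymmetric conjugate addition (Hayashi–Miyaura reaction) of the B-alkenylborane sets C5 under control of (R)-BINAP and leaves a regiodefined boron enolate; n-BuLi turns it into the lithium enolate, which is C-formylated at C10, so the stereocentre and the C10/C20 activation arise together.

Step 2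
Reactants: 6 2-[(4S)-2,2-dimethyl-1,3-dioxolan-4-yl]ethan-1-ol
Product: 7 (4S)-4-(2-iodoethyl)-2,2-dimethyl-1,3-dioxolane
Conditions: I2, PPh3, imidazole, CH2Cl2, 0 °C
Reagents that add atoms: iodine, II
Why: Appel-type iodination of the primary alcohol under buffered conditions leaves the acetonide and the C11 stereocentre untouched.

Step 3
Reactants: 8 1,3-dithiane; 7 (4S)-4-(2-iodoethyl)-2,2-dimethyl-1,3-dioxolane
Product: 10 methyl 2-{2-[(4S)-2,2-dimethyl-1,3-dioxolan-4-yl]ethyl}-1,3-dithiane-2-carboxylate, via alkyl dithiane 9 (not isolated)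
Conditions: n-BuLi, THF, −30 °C; 7, −78 to −20 °C; n-BuLi, −30 °C; ClCO2Me, −78 °C
Reagents that add atoms: methyl chloroformate, COC(=O)Cl
Why: Corey–Seebach alkylation of 2-lithio-1,3-dithiane with the primary iodide, followed by a second lithiation and C-acylation, installs C16 as a dithiane carbon and C15 as the methyl ester (a masked α-keto ester).

Step 4
Reactants: 10 methyl 2-{2-[(4S)-2,2-dimethyl-1,3-dioxolan-4-yl]ethyl}-1,3-dithiane-2-carboxylate
Product: 11 methyl 2-[(3S)-3,4-dihydroxybutyl]-1,3-dithiane-2-carboxylate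
Conditions: PPTS, MeOH, rt
Reagents that add atoms: none
Why: Acid-catalysed transketalisation removes the acetonide, and methanol as solvent keeps the δ-hydroxy ester from lactonising.

Step 5
Reactants: 11 methyl 2-[(3S)-3,4-dihydroxybutyl]-1,3-dithiane-2-carboxylate
Product: 12 methyl 2-[(3S)-3,4-bis(triethylsilyloxy)butyl]-1,3-dithiane-2-carboxylate
Conditions: Et3SiCl, imidazole, DMF, 0 °C
Reagents that add atoms: chlorotriethylsilane, CC[Si](Cl)(CC)CC
Why: Standard silylation of both hydroxyl groups prepares the selective oxidation of the primary position.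

Step 6
Reactants: 12 methyl 2-[(3S)-3,4-bis(triethylsilyloxy)butyl]-1,3-dithiane-2-carboxylate
Product: 13 methyl 2-[(3S)-4-oxo-3-(triethylsilyloxy)butyl]-1,3-dithiane-2-carboxylate
Conditions: (COCl)2, DMSO, CH2Cl2, −78 to −30 °C; Et3N
Reagents that add atoms: none
Why: Under Swern conditions a primary triethylsilyl ether is cleaved and oxidised directly while the secondary one stays, giving the α-silyloxy aldehyde (C9) without separate diol differentiation; the dithiane tolerates the activated sulfoxide.

Step 7
Reactants: 13 methyl 2-[(3S)-4-oxo-3-(triethylsilyloxy)butyl]-1,3-dithiane-2-carboxylate; 14 methyl acrylate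
Product: 15 methyl 2-[(3S)-4-hydroxy-5-(methoxycarbonyl)-3-(triethylsilyloxy)hex-5-en-1-yl]-1,3-dithiane-2-carboxylate (C9 epimers)
Conditions: 14 (excess), DABCO, MeOH (cat.), rt
Reagents that add atoms: none
Why: Morita–Baylis–Hillman reaction of the activated α-oxy aldehyde brings in C7, C8 and C14; the new carbinol centre is lost in step 8, and the short reaction time should limit epimerisation at C11.

Step 8
Reactants: 15 methyl 2-[(3S)-4-hydroxy-5-(methoxycarbonyl)-3-(triethylsilyloxy)hex-5-en-1-yl]-1,3-dithiane-2-carboxylate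
Product: 16 methyl 2-[(3S,4Z)-6-bromo-5-(methoxycarbonyl)-3-(triethylsilyloxy)hex-4-en-1-yl]-1,3-dithiane-2-carboxylate
Conditions: CBr4, PPh3, CH2Cl2, 0 °C
Reagents that add atoms: carbon tetrabromide, BrC(Br)(Br)Br
Why: Appel bromination of a Morita–Baylis–Hillman alcohol proceeds with allylic transposition (SN2′) to the favoured (Z)-2-(bromomethyl)enoate, in which C11 is cis to CH2Br.

Step 9
Reactants: 5 (3R)-3-[(E)-hex-1-enyl]-2-(hydroxymethylidene)-4,4-dimethylcyclohexan-1-one; 16 methyl 2-[(3S,4Z)-6-bromo-5-(methoxycarbonyl)-3-(triethylsilyloxy)hex-4-en-1-yl]-1,3-dithiane-2-carboxylate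
Product: 18 2-formyl ketone with quaternary C10 bearing the C9 side chain [C9–C10 formed; C8=C14 methylene ester; configuration as in the SMILES], via allyl enol ether 17 (not isolated)
Conditions: K2CO3, acetone, rt; then xylenes, BHT, 140 °C
Reagents that add atoms: none
Why: The hindered enolate of the hydroxymethylene ketone is alkylated on the formyl oxygen at C14, and the (E)-allyloxymethylene ketone then undergoes Claisen rearrangement through a chair transition state on the face anti to the pseudo-axial C5 hexenyl group; this sets the quaternary C10 (C20 cis to the C5 side chain) and, through the (Z)-allyl geometry, C9, and regenerates the C8=C14 methylene.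

Step 10
Reactants: 18 2-formyl ketone
Product: 20 α-methylene spiro-δ-lactone ketone (C7–O–C20 lactone; C1 ketone), via hydroxy ester 19 (not isolated)
Conditions: NaBH4, THF/MeOH, −78 °C; then PPTS, toluene, 60 °C
Reagents that add atoms: none
Why: The aldehyde is reduced chemoselectively over the hindered α-quaternary ketone and the esters, and the neopentyl C20 alcohol closes the six-membered lactone onto the C7 methyl ester.

Step 11
Reactants: 20 α-methylene spiro-δ-lactone ketone
Product: 21 C1 alcohol (equatorial, cis to C20)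
Conditions: NaBH4, CeCl3·7H2O, MeOH, −40 °C
Reagents that add atoms: none
Why: Luche reduction; hydride attacks C1 axially, anti to the axial C20 substituent on the neighbouring quaternary C10, giving the equatorial alcohol, and the cerium salt suppresses 1,4-reduction of the methylene lactone.

Step 12
Reactants: 21 C1 alcohol
Product: 22 C1 acetate
Conditions: Ac2O, pyridine, DMAP, CH2Cl2, rt
Reagents that add atoms: acetic anhydride, CC(=O)OC(C)=O
Why: The only free hydroxyl is acetylated at once, which places the acetate before C6–OH exists and blocks translactonisation of C1–OH onto C7.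

Step 13
Reactants: 22 C1 acetate
Product: 23 α-keto ester (C16 ketone)
Conditions: PhI(OCOCF3)2, NaHCO3, MeCN/H2O (9:1), 0 °C
Reagents that add atoms: water, O
Why: Oxidative hydrolysis of the dithiane with the hypervalent iodine reagent is fast under buffered conditions and should spare the alkenes, the silyl ether and the acetate.

Step 14
Reactants: 23 α-keto ester
Product: 24 keto ester aldehyde (C6 aldehyde on C5)
Conditions: O3, CH2Cl2, −78 °C (Sudan Red 7B end point); PPh3
Reagents that add atoms: ozone, [O-][O+]=O
Why: Ozonolysis cleaves the electron-rich 1,2-disubstituted alkene much faster than the electron-poor α-methylene lactone, releasing the C6 aldehyde.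

Step 15
Reactants: 24 keto ester aldehyde
Product: 26 tetracyclic hydroxy keto ester (ring C and cyclopentane closed; C6–OH; C16 ketone), via potassium lactone enolate 25 (not isolated)
Conditions: KN(SiMe3)2 (1.0 equiv), THF, −78 to 0 °C; AcOH
Reagents that add atoms: none
Why: One equivalent of base deprotonates only C13–H of the α-keto ester, and the potassium enolate adds through C13 to C14, the unsubstituted terminus of the α-methylene lactone; the lactone enolate at C8 then adds to the C6 aldehyde held over it by C5–C10, an intramolecular anionic Michael/aldol domino of a well-known type. Ring C closes by 6-(enolexo)-endo-trig attack (C13–C14) and the cyclopentane C5–C6–C8–C9–C10 by 5-(enolexo)-exo-trig attack (C6–C8). C8 is fixed by C10 and C9, because only the lactone face syn to C5 can reach the aldehyde; C6–OH should end up exo (anti to the lactone bridge and the C4 methyls) through an open potassium aldol transition state, which is also the expected thermodynamic outcome of this reversible step; C13 stays α to the C16 ketone and should equilibrate to the equatorial epimer cis to the C11 silyl ether. The domino ends on the stabilised keto ester enolate of the product, which makes it downhill. The selectivities needed are C- over O-alkylation and aldol over Dieckmann closure of C8 onto the C15 ester; the high electrophilicity of the aldehyde and the reversibility of the competing closures should secure them.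

Step 16
Reactants: 26 tetracyclic hydroxy keto ester
Product: 27 11-O-triethylsilyl ether of the target (acrylate installed)
Conditions: Zn, CH2Br2, TiCl4, THF/CH2Cl2, 0 °C to rt
Reagents that add atoms: dibromomethane, BrCBr
Why: Takai–Lombardo methylenation is non-basic and ketone-selective, so it should convert the C16 ketone into the C16=C17 methylene without retro-aldol opening at C6/C8 and without touching lactone, esters or free hydroxyl.

Step 17
Reactants: 27 11-O-triethylsilyl ether of the target
Product: 28 CNP0421185.1 (1S,5R,6S,8S,9S,10S,11S,13S)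
Conditions: HF·pyridine, THF/pyridine, 0 °C
Reagents that add atoms: none
Why: Buffered fluoride desilylation frees C11–OH under conditions that should leave the acetate, the lactone and the acrylate intact.

**Compound list**

1 | 4,4-dimethylcyclohex-2-en-1-one | CC1(C)CCC(=O)C=C1 | starting material
2 | hex-1-yne | CCCCC#C | starting material
3 | B-[(E)-hex-1-enyl]-9-borabicyclo[3.3.1]nonane | CCCC/C=C/B1C2CCCC1CCC2 | intermediate (not isolated)
4 | 9-{[(3S)-3-[(E)-hex-1-enyl]-4,4-dimethylcyclohex-1-en-1-yl]oxy}-9-borabicyclo[3.3.1]nonane | CCCC/C=C/[C@H]1C=C(OB2C3CCCC2CCC3)CCC1(C)C | intermediate (not isolated)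
5 | (3R)-3-[(E)-hex-1-enyl]-2-(hydroxymethylidene)-4,4-dimethylcyclohexan-1-one | O=C1CCC(C)(C)[C@@H](/C=C/CCCC)C1=CO | intermediate
6 | 2-[(4S)-2,2-dimethyl-1,3-dioxolan-4-yl]ethan-1-ol | OCC[C@H]1COC(C)(C)O1 | starting material
7 | (4S)-4-(2-iodoethyl)-2,2-dimethyl-1,3-dioxolane | ICC[C@H]1COC(C)(C)O1 | intermediate
8 | 1,3-dithiane | C1CSCSC1 | starting material
9 | 2-{2-[(4S)-2,2-dimethyl-1,3-dioxolan-4-yl]ethyl}-1,3-dithiane | C1CSC(CC[C@H]2COC(C)(C)O2)SC1 | intermediate (not isolated)
10 | methyl 2-{2-[(4S)-2,2-dimethyl-1,3-dioxolan-4-yl]ethyl}-1,3-dithiane-2-carboxylate | COC(=O)C1(SCCCS1)CC[C@H]2COC(C)(C)O2 | intermediate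
11 | methyl 2-[(3S)-3,4-dihydroxybutyl]-1,3-dithiane-2-carboxylate | COC(=O)C1(SCCCS1)CC[C@H](O)CO | intermediate
12 | methyl 2-[(3S)-3,4-bis(triethylsilyloxy)butyl]-1,3-dithiane-2-carboxylate | COC(=O)C1(SCCCS1)CC[C@H](O[Si](CC)(CC)CC)CO[Si](CC)(CC)CC | intermediate
13 | methyl 2-[(3S)-4-oxo-3-(triethylsilyloxy)butyl]-1,3-dithiane-2-carboxylate | COC(=O)C1(SCCCS1)CC[C@H](O[Si](CC)(CC)CC)C=O | intermediate
14 | methyl acrylate | C=CC(=O)OC | starting material
15 | methyl 2-[(3S)-4-hydroxy-5-(methoxycarbonyl)-3-(triethylsilyloxy)hex-5-en-1-yl]-1,3-dithiane-2-carboxylate (C9 epimers) | COC(=O)C1(SCCCS1)CC[C@H](O[Si](CC)(CC)CC)C(O)C(=C)C(=O)OC | intermediate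
16 | methyl 2-[(3S,4Z)-6-bromo-5-(methoxycarbonyl)-3-(triethylsilyloxy)hex-4-en-1-yl]-1,3-dithiane-2-carboxylate | COC(=O)C1(SCCCS1)CC[C@H](O[Si](CC)(CC)CC)/C=C(\CBr)C(=O)OC | intermediate
17 | (E)-allyloxymethylidene ketone: enol ether of 5 (through the C20 oxygen) with the C14 methylene of 16 | O=C1CCC(C)(C)[C@@H](/C=C/CCCC)/C1=C\OC/C(C(=O)OC)=C\[C@@H](O[Si](CC)(CC)CC)CCC2(SCCCS2)C(=O)OC | intermediate (not isolated)
18 | 2-formyl ketone: C10 quaternary (CHO, C9 side chain), C9 bearing the 1-(methoxycarbonyl)vinyl group and the C11(OSiEt3)–C12–C13–dithiane ester chain, (E)-hexenyl at C5 | COC(=O)C2(SCCCS2)CC[C@H](O[Si](CC)(CC)CC)[C@H](C(=C)C(=O)OC)[C@]1(C=O)C(=O)CCC(C)(C)[C@H]1/C=C/CCCC | intermediate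
19 | hydroxy ester: 18 with C20 as CH2OH | COC(=O)C2(SCCCS2)CC[C@H](O[Si](CC)(CC)CC)[C@H](C(=C)C(=O)OC)[C@]1(CO)C(=O)CCC(C)(C)[C@H]1/C=C/CCCC | intermediate (not isolated)
20 | α-methylene spiro-δ-lactone ketone (lactone C7–O–C20 spiro at C10 to ring A; C1 ketone) | COC(=O)C3(SCCCS3)CC[C@H](O[Si](CC)(CC)CC)[C@@H]1C(=C)C(=O)OC[C@]12C(=O)CCC(C)(C)[C@H]2/C=C/CCCC | intermediate
21 | C1 alcohol of 20 (OH equatorial, cis to C20) | COC(=O)C3(SCCCS3)CC[C@H](O[Si](CC)(CC)CC)[C@@H]1C(=C)C(=O)OC[C@]12[C@@H](O)CCC(C)(C)[C@H]2/C=C/CCCC | intermediate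
22 | C1 acetate of 21 | COC(=O)C3(SCCCS3)CC[C@H](O[Si](CC)(CC)CC)[C@@H]1C(=C)C(=O)OC[C@]12[C@@H](OC(C)=O)CCC(C)(C)[C@H]2/C=C/CCCC | intermediate
23 | α-keto ester (dithiane of 22 replaced by C16=O) | COC(=O)C(=O)CC[C@H](O[Si](CC)(CC)CC)[C@@H]1C(=C)C(=O)OC[C@]12[C@@H](OC(C)=O)CCC(C)(C)[C@H]2/C=C/CCCC | intermediate
24 | keto ester aldehyde (hexenyl of 23 replaced by the C6 aldehyde) | COC(=O)C(=O)CC[C@H](O[Si](CC)(CC)CC)[C@@H]1C(=C)C(=O)OC[C@]12[C@@H](OC(C)=O)CCC(C)(C)[C@H]2C=O | intermediate
25 | potassium lactone enolate after the Michael closure (ring C closed; C8=C7 enolate; C6 aldehyde free) | COC(=O)C(=O)[C@@H]1C[C@H](O[Si](CC)(CC)CC)[C@@H]2C(C1)=C([O-])OC[C@]23[C@@H](OC(C)=O)CCC(C)(C)[C@H]3C=O.[K+] | intermediate (not isolated)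
26 | tetracyclic hydroxy keto ester (C13–C14 and C6–C8 closed; C6–OH; C16 ketone; C11–OSiEt3; C1–OAc) | COC(=O)C(=O)[C@@H]1C[C@H](O[Si](CC)(CC)CC)[C@@H]2[C@]3(C1)C(=O)OC[C@]21[C@@H](OC(C)=O)CCC(C)(C)[C@H]1[C@@H]3O | intermediate
27 | 11-O-triethylsilyl ether of the target | C=C(C(=O)OC)[C@@H]1C[C@H](O[Si](CC)(CC)CC)[C@@H]2[C@]3(C1)C(=O)OC[C@]21[C@@H](OC(C)=O)CCC(C)(C)[C@H]1[C@@H]3O | intermediate
28 | CNP0421185.1 (1S,5R,6S,8S,9S,10S,11S,13S) | C=C(C(=O)OC)[C@@H]1C[C@H](O)[C@@H]2[C@]3(C1)C(=O)OC[C@]21[C@@H](OC(C)=O)CCC(C)(C)[C@H]1[C@@H]3O | target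

**Step count and risks**

Total: 17 steps. Longest linear sequence: 16 steps (steps 2–8, then 9–17).

Steps most likely to fail:

1. Step 15. The lactone enolate at C8 may be protonated before it reaches the aldehyde, so the domino stops after the Michael closure. C8 may instead close onto the C15 ester, the aldol may take the wrong facial course at C6, or the acetyl group may migrate from O1. Fallback, from 24 back to 26: the keto ester of 24 is converted with Me3SiCl/Et3N into its (Z)-trimethylsilyl enol ether F1. A catalytic amount of tetrabutylammonium difluorotriphenylsilicate in THF at −78 °C then triggers a silicon-transfer Mukaiyama–Michael/aldol sequence, in which each anionic intermediate is capped by silyl transfer, giving the C6 trimethylsilyl ether F2. Citric acid in methanol removes the trimethylsilyl group and returns 26.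

2. Step 9. Alkylation may occur on carbon (C10 to C14, no transposition) instead of on the formyl oxygen. The C9 configuration may also be eroded through the (Z)-enol ether or a boat transition state. Fallback, from 15 and 5 back to 18: alcohol 15 is converted with Boc2O/DMAP into the tert-butyl carbonate F3. A tertiary-amine Lewis base catalyst (DABCO, or the member of the (DHQD)2PHAL/(DHQ)2PHAL pair that gives the drawn configuration) then effects the SN2′/SN2′ allylic alkylation of 5 at C10 with F3, forming the C9–C10 bond directly, with C9 set by the catalyst and C10 by the C5 side chain, and gives 18.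

3. Step 1. The rhodium alkenyl may add sluggishly or with poor facial selectivity to the hindered β-carbon next to the gem-dimethyl group, and the lithium enolate may be formylated on oxygen. Fallback, from 1 and 2 back to 5: hydrozirconation of 2 with Cp2Zr(H)Cl, 1,4-addition to 1 catalysed by [Rh(cod)(MeCN)2]BF4/(R)-BINAP, and trapping of the zirconium enolate with monomeric formaldehyde gives the trans β-hydroxymethyl ketone F4. Dess–Martin periodinane oxidation of F4 returns 5.

Further compounds
F1 | step 15 | (Z)-trimethylsilyl enol ether of the keto ester of 24 | COC(=O)/C(O[Si](C)(C)C)=C/C[C@H](O[Si](CC)(CC)CC)[C@@H]1C(=C)C(=O)OC[C@]12[C@@H](OC(C)=O)CCC(C)(C)[C@H]2C=O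
F2 | step 15 | 6-O-trimethylsilyl ether of 26 | COC(=O)C(=O)[C@@H]1C[C@H](O[Si](CC)(CC)CC)[C@@H]2[C@]3(C1)C(=O)OC[C@]21[C@@H](OC(C)=O)CCC(C)(C)[C@H]1[C@@H]3O[Si](C)(C)C
F3 | step 9 | tert-butyl carbonate of 15 (C9 epimers) | COC(=O)C1(SCCCS1)CC[C@H](O[Si](CC)(CC)CC)C(OC(=O)OC(C)(C)C)C(=C)C(=O)OC
F4 | step 1 | trans-3-[(E)-hex-1-enyl]-2-(hydroxymethyl)-4,4-dimethylcyclohexan-1-one | O=C1CCC(C)(C)[C@@H](/C=C/CCCC)[C@@H]1CO
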